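**Remark on numbering, and one assumption.** Atoms keep the numbers of shikimic acid throughout: C1 carries the exocyclic carbon C7, and C3, C4, C5 are the three carbinol carbons of shikimic acid. In this numbering target 10 has the double bond C1=C6, O7 and O2 benzoylated, O3 acetylated, and O4–H and O5–H free. β is the ring face of O3 and O4; α is the face of O5 (and of O2 in 10). BDA is the butane-2,3-diacetal, (2S,3S)-2,3-dimethoxybutane-2,3-diyl, bridging O4 and O5 as a trans-fused 1,4-dioxane with both OMe groups axial. Assumption: this trans-fused diacetal holds the cyclohexene in the half-chair with O4 and O5 equatorial, as is general for such diacetals.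

## The problem

Target 10 is a cyclohexene with a benzoyloxymethyl branch on one alkene carbon (C1–C7) and four contiguous oxygenated stereocentres C2–C5: O2/O3 trans, O3/O4 cis, O4/O5 trans, with O2 and O5 cis across C1=C6. The carbon skeleton is trivial. The difficulty is the relative and absolute configuration of four adjacent secondary carbinol carbons and, above all, five oxygen atoms in three states: benzoates on O2 and O7, acetate on O3, free O4–H and O5–H, with the acetate cis to a free hydroxyl. Every stereocentre has a neighbour that could control it, but a route that builds the tetrol first must then tell apart four secondary hydroxyl groups of similar reactivity, and that invites acyl migration. The two allylic esters and the allylic alcohol can ionise under strong acid or Pd(0), and the esters rule out strong base, hydride and organometallic reagents late in the route. The enabling feature is that C3(OAc), C4(OH) and C5(OH) of 10 have the cis/trans pattern and the absolute configuration of C3, C4, C5 of (−)-shikimic acid 1, with C7 as its carboxyl carbon; only the double bond lies on the other side of C1 (C1=C6, not C1=C2) and C2 carries the fourth oxygen. The array H–C6=C1–C2–O is what an ene reaction of singlet oxygen gives from a C1=C2 alkene with a C6 methylene group, so one reaction can move the double bond and create the C2–O bond and stereocentre. The two free hydroxyls are the trans-diequatorial O4/O5 pair of 1, so a single diacetal can mask and release exactly these two.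

## Retrosynthesis

**10 ⇒ 9.** The cut is at the two acetal C–O bonds on O4 and O5. An acetonide would take the cis pair O3/O4, and silyl ethers would need selective introduction. The diacetal takes the trans-diequatorial pair, which is the pair that is free in 10, so the last step uncovers both hydroxyls at once and no polyol is ever acylated selectively. The forward step must hydrolyse the diacetal without moving the O3 acetate to the cis O4–H and without ionising the allylic benzoates.

**9 ⇒ 8.** The cut is the acyl C–O bond of the O2 benzoate. Alcohol 8 has one free hydroxyl, so the acylation is unambiguous. Bringing benzoate in together with the C2–O bond (carboxylate SN2′ or π-allyl chemistry) would need a leaving group at C6 that 1 does not offer. The forward step must acylate a hindered pseudo-axial allylic alcohol; the diacetal keeps O2 and O3 trans-diaxial, which excludes acetyl migration.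

**8 ⇒ 6 (through 7), the key disconnection.** The C2–O bond is cut, the hydrogen is returned to C6 and the double bond goes back to C1=C2 (retro-ene). This turns 8 into a plain derivative of 1 with all three original stereocentres intact. The obvious mapping of 1 onto 10, with its C1=C2 bond as the target alkene, fails: it puts the cis O3/O4 pair where 10 has a trans pair and the reverse. Shifting the register by one carbon makes all three centres coincide. The neighbouring options are weaker:
- Epoxidation of C1=C2 followed by isomerisation takes two steps and runs under acid or base, where the neighbouring O3 and O7 esters participate.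
- Selenium dioxide oxidises C6 without moving the double bond.
- Dehydration to a diene followed by 1,4-oxygenation erases C5.

The forward reaction must attack C2 from the α face only and take hydrogen from C6 only, on an alkene made electron-poor by two allylic acyloxy groups.

**6 ⇒ 5 ⇒ 4.** The cuts are the acyl C–O bonds at O3 and O7. Both esters belong to the target and are placed before the key step on purpose. A free O3–H would steer singlet oxygen to the β face through hydrogen bonding, and acyloxy groups on C3 and C7 make their geminal C–H bonds poor partners for the ene reaction. Diol 4 has one primary and one hindered secondary hydroxyl, so the forward step must distinguish them.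

**4 ⇒ 3 ⇒ 1.** Ester reduction, then the diacetal and the methyl ester are traced back to 1. No C–C bond and no stereocentre is made before the key step; 1 supplies all seven carbons and three of the four stereocentres. The diacetal formation must select O4/O5 over O3/O4.

## Roads not taken

**Alternative 1: carbohydrate chiral pool and ring-closing metathesis (the most obvious).** The cut is C1=C6 together with C1–C2. D-arabinose supplies C5, C4 and C3 (its C2–C4). The aldehyde A1 would be joined to methyl acrylate in a Baylis–Hillman reaction to give diene A2, and metathesis would close the ring. C2 would be set in an acyclic addition with weak control. Four hydroxyls would need three kinds of protecting group built up on the pentose. The acrylate ester would have to be reduced after ring closure, before any acyl group is placed. Far more than seven steps result, most of them protecting-group traffic. The chosen plan starts from a ring in which the oxygens are already differentiated.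

**Alternative 2: catalytic desymmetrisation of a meso endoperoxide.** The O2/O5 cis, O3/O4 cis pattern is that of conduritol A. The meso diene acetonide A3 with singlet oxygen would give meso endoperoxide A4, and an enantioselective base-catalysed Kornblum–DeLaMare rearrangement would give hydroxy enone A5. The absolute configuration would then rest on the enantiomeric purity delivered by the catalyst. C7 would still have to be attached by a C–C bond formation at the α-carbon. Reduction of the C2 ketone next to the cis-fused dioxolane is expected from the open face, placing O2 cis to O3, so an inversion in the presence of O5–H would follow. The acetonide also leaves the O3/O4 distinction unsolved. The chosen plan takes configuration, C7 and the O3-versus-O4/O5 distinction from 1.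

**Alternative 3: biomimetic arene-oxide logic.** The trans-diol diene A6 would be benzoylated at O2, epoxidised at C4=C5 syn to O3–H and acetylated to vinyl epoxide A7; water would open it at the allylic C5 with inversion to give 10. A6 is not commercially available in enantiopure form. Its two secondary hydroxyls would have to be acylated selectively. The final hydrolysis has three outlets on the same allyl system: C5 (wanted), the tertiary C1 by SN2′, and cis opening. The route would therefore stake everything on an uncontrolled last step, whereas the chosen plan carries C4 and C5 untouched from 1.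

Key step: step 5

## Steps

Step 1
Reactants: 1 (−)-shikimic acid
Product: 3 methyl 4,5-O-BDA-shikimate (O3–H free), via methyl shikimate 2 (not isolated)
Conditions: MeOH, CSA (cat.), reflux; then butane-2,3-dione, HC(OMe)3, reflux
Reagents that add atoms: methanol CO; butane-2,3-dione CC(=O)C(C)=O
Why: Fischer esterification followed by Ley butane-2,3-diacetal formation under thermodynamic control (trimethyl orthoformate removes water); only the trans-diequatorial O4/O5 pair can give the trans-fused dioxane with two axial OMe groups, so the allylic O3–H stays free. No stereocentre of 1 is touched, and the two acetal carbons take their configuration from the diol.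

Step 2
Reactants: 3 methyl 4,5-O-BDA-shikimate
Product: 4 4,5-O-BDA-protected 1-(hydroxymethyl)cyclohex-1-ene-3β,4β,5α-triol (C7–OH and O3–H free)
Conditions: DIBAL-H (4 equiv), CH2Cl2, −78 → −20 °C; aq. Rochelle salt
Reagents that add atoms: none
Why: 1,2-reduction of the conjugated methyl ester to the primary allylic alcohol with DIBAL-H; the free O3–H only consumes one hydride, and the diacetal and the alkene are inert at low temperature.

Step 3
Reactants: 4 the 7,3-diol
Product: 5 7-O-benzoate of 4 (O3–H free)
Conditions: BzCl (1.05 equiv), pyridine, CH2Cl2, −40 → −20 °C
Reagents that add atoms: benzoyl chloride O=C(Cl)c1ccccc1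
Why: Chemoselective acylation: the primary allylic C7–OH reacts well before the pseudo-axial secondary O3–H, which is flanked by the dioxane ring.

Step 4
Reactants: 5 the 7-O-benzoate
Product: 6 3-O-acetyl-7-O-benzoyl derivative of 4
Conditions: Ac2O, pyridine, DMAP (cat.), CH2Cl2, 0 °C → rt
Reagents that add atoms: acetic anhydride CC(=O)OC(C)=O
Why: DMAP-catalysed acetylation of the only remaining hydroxyl; the acetate removes the hydrogen-bond donor at O3 and shields the β face of C2 for the next step.

Step 5
Reactants: 6 the 3-O-acetyl-7-O-benzoyl C1=C2 alkene
Product: 8 2α-hydroxy-3β-acetoxy-1-(benzoyloxymethyl)-4β,5α-O-BDA-cyclohex-1(6)-ene, via allylic hydroperoxide 7 (not isolated)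
Conditions: O2, TPP (cat.), white LED, CDCl3 (or CCl4), 0–5 °C; then PPh3, 0 °C → rt
Reagents that add atoms: dioxygen O=O
Why: Schenck ene reaction: photosensitised singlet oxygen bonds to C2 of the C1=C2 double bond through a perepoxide-like transition state and takes the allylic hydrogen from C6 on the same face, so the double bond moves to C1=C6 and C2 gains an OOH group (7); PPh3 then reduces O–OH to OH in the same flask. The closest known reactions are the photooxygenations of 1-substituted cyclohexenes and of trisubstituted alkenes with allylic acyloxy groups to transposed allylic hydroperoxides. No ring is closed. The step needs regioselectivity for C6–H, and the substrate secures it three ways: C3–H and C7–H2 sit on acyloxy-bearing carbons, whose C–H bonds singlet oxygen abstracts only reluctantly; C3–H is pseudo-equatorial and lies near the alkene plane; and C7 is on the less substituted side of the alkene, while the cis effect favours the ring side. The new stereocentre C2 is controlled by the diacetal and the C3 acetate: with O4/O5 locked equatorial, the C3–OAc is pseudo-axial on the β face and the only axial C6–H is on the α face, so the suprafacial ene reaction must use the α face and places O2 trans to O3 and cis to O5, as in 10. C3, C4 and C5 are not touched, and esters, diacetal and the new allylic alcohol are inert to singlet oxygen and PPh3. The hydroxyl-directing effect that would send oxygen to the β face is switched off because O3 and O7 are acylated.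

Step 6
Reactants: 8 the 2α-alcohol
Product: 9 2α-benzoyloxy-3β-acetoxy-1-(benzoyloxymethyl)-4β,5α-O-BDA-cyclohex-1(6)-ene
Conditions: BzCl (2 equiv), pyridine, DMAP (cat.), CH2Cl2, 0 °C → rt
Reagents that add atoms: benzoyl chloride O=C(Cl)c1ccccc1
Why: DMAP-catalysed benzoylation of the single free hydroxyl; O2 and O3 are held trans-diaxial, so the acetate cannot migrate, and a benzoyl shift from O7 to O2 would be corrected by the excess reagent to the same product.

Step 7
Reactants: 9 the fully acylated diacetal
Product: 10 [(3R,4S,5S,6S)-5-acetoxy-6-(benzoyloxy)-3,4-dihydroxycyclohex-1-en-1-yl]methyl benzoate (target)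
Conditions: TFA/H2O (9:1), 0 °C → rt, short contact; co-evaporation with toluene
Reagents that add atoms: none
Why: Acid hydrolysis of the butane-2,3-diacetal, the standard release of such trans-diols; carboxylic esters survive brief aqueous TFA, and the electron-poor allylic benzoates should not ionise. No stereocentre is involved.

## Compound list

1 | (−)-shikimic acid, (3R,4S,5R)-3,4,5-trihydroxycyclohex-1-ene-1-carboxylic acid | OC(=O)C1=C[C@@H](O)[C@@H](O)[C@H](O)C1 | starting material
2 | methyl shikimate | COC(=O)C1=C[C@@H](O)[C@@H](O)[C@H](O)C1 | intermediate (not isolated)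
3 | methyl 4,5-O-BDA-shikimate, O3–H free | COC(=O)C1=C[C@@H](O)[C@H]2O[C@@](OC)(C)[C@](OC)(C)O[C@@H]2C1 | intermediate
4 | 4,5-O-BDA-protected 1-(hydroxymethyl)cyclohex-1-ene-3β,4β,5α-triol | OCC1=C[C@@H](O)[C@H]2O[C@@](OC)(C)[C@](OC)(C)O[C@@H]2C1 | intermediate
5 | 7-O-benzoate of 4 | O=C(OCC1=C[C@@H](O)[C@H]2O[C@@](OC)(C)[C@](OC)(C)O[C@@H]2C1)c1ccccc1 | intermediate
6 | 3-O-acetyl-7-O-benzoyl derivative of 4 | O=C(OCC1=C[C@@H](OC(C)=O)[C@H]2O[C@@](OC)(C)[C@](OC)(C)O[C@@H]2C1)c1ccccc1 | intermediate
7 | 2α-hydroperoxide: 3β-acetoxy-1-(benzoyloxymethyl)-4β,5α-O-BDA-cyclohex-1(6)-en-2α-yl hydroperoxide | C1=C(COC(=O)c3ccccc3)[C@H](OO)[C@@H](OC(C)=O)[C@H]2O[C@@](OC)(C)[C@](OC)(C)O[C@H]12 | intermediate (not isolated)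
8 | 2α-alcohol: 2α-hydroxy-3β-acetoxy-1-(benzoyloxymethyl)-4β,5α-O-BDA-cyclohex-1(6)-ene | C1=C(COC(=O)c3ccccc3)[C@H](O)[C@@H](OC(C)=O)[C@H]2O[C@@](OC)(C)[C@](OC)(C)O[C@H]12 | intermediate
9 | 2α-benzoate of 8 | C1=C(COC(=O)c3ccccc3)[C@H](OC(=O)c3ccccc3)[C@@H](OC(C)=O)[C@H]2O[C@@](OC)(C)[C@](OC)(C)O[C@H]12 | intermediate
10 | [(3R,4S,5S,6S)-5-acetoxy-6-(benzoyloxy)-3,4-dihydroxycyclohex-1-en-1-yl]methyl benzoate | CC(=O)O[C@H]1[C@@H](O)[C@H](O)C=C(COC(=O)c2ccccc2)[C@@H]1OC(=O)c1ccccc1 | target

## Step count and risk

Total: 7 steps. Longest linear sequence: 7 steps (1 → 10).

**Step 5 (key step).** The alkene carries two allylic acyloxy groups and should react slowly with electrophilic singlet oxygen. Long irradiation may let physical quenching and sensitiser bleaching dominate, and a minor abstraction of C7–H (to an enol benzoate) or a radical allyl shift of the hydroperoxide before reduction may erode the yield.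

Fallback (sets out from 1, comes back at 10): the double bond is placed by a palladium-catalysed cis-1,4 opening of a diene monoepoxide instead of an ene reaction.
- 1 is esterified as in step 1 (2), and the cis O3/O4 pair is closed with 2,2-dimethoxypropane/CSA to methyl 3,4-O-isopropylidene shikimate F1.
- Tf2O/pyridine gives the 5-O-triflate F2, which CsOAc in DMF eliminates towards C6 to the cyclohexa-1,5-diene ester F3.
- mCPBA attacks only C5=C6 (the other double bond is an acrylate), from the α face anti to the dioxolane, to give the 5α,6α-epoxide F4.
- DIBAL-H at −78 °C reduces the ester to the epoxy alcohol F5, and BzCl/pyridine gives the epoxy benzoate F6.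
- Pd(PPh3)4 (cat.) and benzoic acid in THF open the vinyl epoxide with double inversion: Pd enters anti to the epoxide oxygen, and benzoate attacks anti to Pd at the π-allyl terminus C2, remote from the alkoxide. The product is the 2α-benzoate 5α-alcohol F7, with C1=C6 in place and O2 and O5 set and distinguished.
- Aqueous acetic acid removes the acetonide to give triol F8.
- Triethyl orthoacetate/CSA closes the cis O3/O4 pair to the cyclic orthoacetate F9. Mild aqueous acid opens it with the acetyl group left on the axial oxygen; this is O3, because the O2 benzoate stays pseudo-axial to avoid A(1,2) strain with C7. The product is 10.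

This route is longer, erases and rebuilds C5, and ends on a conformational preference, which is why it is the fallback and not the plan.

**Step 3.** Acylation may run on to the 3,7-dibenzoate or partly occur at O3, because the selectivity rests only on the primary/secondary rate difference.

Fallback (sets out from 4, comes back at 6): TBSCl/imidazole silylates only the primary hydroxyl to the 7-O-silyl ether F10. Ac2O/pyridine/DMAP gives the 3-O-acetate F11. HF·pyridine removes the silyl group to the 7-alcohol F12; an acetyl shift from O3 to O7 would need a seven-membered transition state across the double bond. BzCl/pyridine then gives 6.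

**Step 7.** The acetate may migrate from O3 to the newly freed cis O4–H under acid, or the diacetal may cleave incompletely if the contact time is kept short to avoid this.

Fallback (sets out from 9, comes back at 10): the acetate is removed before the acid step and put back afterwards by a stereoelectronically controlled orthoester opening. HCl in methanol (AcCl/MeOH, 0 °C) cleaves acetates much faster than benzoates and leaves the diacetal intact, since it is formed under such conditions; this gives the 3-alcohol F13. TFA/H2O then gives triol F8, which has no acetate to migrate. Triethyl orthoacetate/CSA gives the orthoacetate F9, and mild aqueous acid opens it to 10 as in the fallback to step 5.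

## Further compounds

F1 | step 5 | methyl 3,4-O-isopropylidene shikimate | COC(=O)C1=C[C@H]2OC(C)(C)O[C@H]2[C@H](O)C1
F2 | step 5 | methyl 3,4-O-isopropylidene-5-O-triflyl shikimate | COC(=O)C1=C[C@H]2OC(C)(C)O[C@H]2[C@H](OS(=O)(=O)C(F)(F)F)C1
F3 | step 5 | methyl (3R,4S)-3,4-O-isopropylidene-3,4-dihydroxycyclohexa-1,5-diene-1-carboxylate | COC(=O)C1=C[C@H]2OC(C)(C)O[C@H]2C=C1
F4 | step 5 | 5α,6α-epoxide of F3 | COC(=O)C1=C[C@H]2OC(C)(C)O[C@H]2[C@@H]3O[C@H]13
F5 | step 5 | epoxy allylic alcohol (C7–OH) from F4 | OCC1=C[C@H]2OC(C)(C)O[C@H]2[C@@H]3O[C@H]13
F6 | step 5 | 7-O-benzoate of F5 | O=C(OCC1=C[C@H]2OC(C)(C)O[C@H]2[C@@H]3O[C@H]13)c1ccccc1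
F7 | step 5 | 2α-benzoyloxy-5α-hydroxy-3β,4β-O-isopropylidene-1-(benzoyloxymethyl)cyclohex-1(6)-ene | C1=C(COC(=O)c3ccccc3)[C@H](OC(=O)c3ccccc3)[C@H]2OC(C)(C)O[C@H]2[C@@H]1O
F8 | step 5 | 2α-benzoyloxy-1-(benzoyloxymethyl)cyclohex-1(6)-ene-3β,4β,5α-triol (3-O-deacetyl-10) | C1=C(COC(=O)c2ccccc2)[C@H](OC(=O)c2ccccc2)[C@@H](O)[C@@H](O)[C@@H]1O
F9 | step 5 | 3,4-O-(1-ethoxyethylidene) orthoacetate of F8 (both epimers at the orthoester carbon) | C1=C(COC(=O)c3ccccc3)[C@H](OC(=O)c3ccccc3)[C@H]2OC(C)(OCC)O[C@H]2[C@@H]1O
F10 | step 3 | 7-O-TBS ether of 4 | CC(C)(C)[Si](C)(C)OCC1=C[C@@H](O)[C@H]2O[C@@](OC)(C)[C@](OC)(C)O[C@@H]2C1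
F11 | step 3 | 3-O-acetyl-7-O-TBS derivative of 4 | CC(C)(C)[Si](C)(C)OCC1=C[C@@H](OC(C)=O)[C@H]2O[C@@](OC)(C)[C@](OC)(C)O[C@@H]2C1
F12 | step 3 | 3-O-acetyl derivative of 4 (C7–OH free) | OCC1=C[C@@H](OC(C)=O)[C@H]2O[C@@](OC)(C)[C@](OC)(C)O[C@@H]2C1
F13 | step 7 | 3-O-deacetyl-9 (O3–H free, dibenzoate, BDA) | C1=C(COC(=O)c3ccccc3)[C@H](OC(=O)c3ccccc3)[C@@H](O)[C@H]2O[C@@](OC)(C)[C@](OC)(C)O[C@H]12
A1 | alternative 1 | D-arabinose-derived (2S,3S,4R)-2-O-TBS-3,4-di-O-PMB-hex-5-enal | O=C[C@@H](O[Si](C)(C)C(C)(C)C)[C@@H](OCc1ccc(OC)cc1)[C@H](OCc1ccc(OC)cc1)C=C
A2 | alternative 1 | Baylis–Hillman diene, methyl 2-methylene-3-hydroxy-4-O-TBS-5,6-di-O-PMB-oct-7-enoate | C=C(C(=O)OC)[C@H](O)[C@@H](O[Si](C)(C)C(C)(C)C)[C@@H](OCc1ccc(OC)cc1)[C@H](OCc1ccc(OC)cc1)C=C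
A3 | alternative 2 | meso cis-5,6-O-isopropylidene-cyclohexa-1,3-diene-5,6-diol | C1=C[C@H]2OC(C)(C)O[C@H]2C=C1
A4 | alternative 2 | meso endoperoxide of A3 (peroxide anti to the dioxolane) | C1=C[C@@H]2OO[C@H]1[C@@H]1OC(C)(C)O[C@H]21
A5 | alternative 2 | 4-hydroxy-5,6-O-isopropylidene-cyclohex-2-enone (carbonyl = C2, hydroxyl on C5α, dioxolane on O3/O4) | C1=CC(=O)[C@H]2OC(C)(C)O[C@H]2[C@@H]1O
A6 | alternative 3 | trans-2α,3β-dihydroxy-cyclohexa-1(6),4-dien-1-ylmethyl benzoate | C1=C(COC(=O)c2ccccc2)[C@H](O)[C@@H](O)C=C1
A7 | alternative 3 | 4β,5β-epoxide with 2α-benzoate, 3β-acetate and 7-benzoate on the C1=C6 cyclohexene | C1=C(COC(=O)c3ccccc3)[C@H](OC(=O)c3ccccc3)[C@@H](OC(C)=O)[C@H]2O[C@@H]12
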